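## Retrosynthetic overview

1. Ring numbering: C1 (OMe), C2 (H), C3 (CH2CH2Ph), C4 (OMe), C5 (OMe), C6 (CH2CH2CMe2OH).
2. Feature used: the oxygens on C1 and C5 flank the C6 chain as in a 2-alkylresorcinol. C4-OMe and C3-phenethyl sit like the α-methoxy carbon and the ketone carbon of a 3-oxoacyl unit. C2-H can be the site of a lost ester.
3. Late stage: the tertiary alcohol comes from Markovnikov hydration of a C6 prenyl group, the C1 and C5 methyl ethers from O-methylation, and C2-H from saponification and decarboxylation of a resorcylate.
4. Ring formation (the only ring made; the phenyl ring is bought in with 7): a [3+3] cyclocondensation forms C5–C6 and C2–C3. The partners are bis(silyloxy)diene 5 (C2, C1, C6) and ketal-masked 2-methoxy-3-oxoacyl chloride 11 (C5, C4, C3).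
5. Fragments: 5 from methyl acetoacetate and prenyl bromide; 11 from methyl methoxyacetate and 3-phenylpropanoyl chloride.

Key step: step 8

Assumption: the target has no stereocentre; 8–13 are used as racemates or diastereomer mixtures and 4 and 5 as E/Z mixtures, because these elements vanish on aromatisation; enolates and other deprotonated forms of a numbered compound are not numbered separately; the C3 ketone is masked as the 1,3-dioxolane, the ketal that does not shed alcohol on the way to the acid chloride.

## Route

Step 1
Reactants: 1 methyl acetoacetate; 2 prenyl bromide (1-bromo-3-methylbut-2-ene)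
Product: 3 methyl 7-methyl-3-oxooct-6-enoate
Conditions: NaH, THF, 0 °C; n-BuLi, 0 °C; 2, 0 → 20 °C; cold 1 M HCl
Reagents that add atoms: none
Why: γ-Alkylation of a β-keto ester dianion: the terminal carbanion, the last formed and most basic site, alone displaces the allylic bromide (SN2), so the prenyl group is placed on C4 of the keto ester and no C2 alkylation is expected.

Step 2
Reactants: 3 methyl 7-methyl-3-oxooct-6-enoate
Product: 4 methyl 7-methyl-3-(trimethylsilyloxy)octa-2,6-dienoate
Conditions: Me3SiCl, Et3N, toluene, 20 °C; filtration under N2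
Reagents that add atoms: chlorotrimethylsilane, C[Si](C)(C)Cl
Why: O-silylation of the enolisable β-keto ester under amine base gives the 3-silyloxy enoate, the usual first stage on the way to a 1,3-bis(silyloxy)diene, and neither the ester nor the remote alkene reacts.

Step 3
Reactants: 4 methyl 7-methyl-3-(trimethylsilyloxy)octa-2,6-dienoate
Product: 5 1-methoxy-7-methyl-1,3-bis(trimethylsilyloxy)octa-1,3,6-triene
Conditions: LiN(i-Pr)2, THF, −78 °C; Me3SiCl, −78 → 20 °C; evaporation, hexane, filtration (no water)
Reagents that add atoms: chlorotrimethylsilane, C[Si](C)(C)Cl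
Why: Kinetic γ-deprotonation of the 3-silyloxy enoate gives the extended ester dienolate, which is silylated on oxygen to the silyl ketene acetal (standard bis(silyloxy)diene preparation); the diene is labile to water and is therefore freed from salts without it and used at once.

Step 4
Reactants: 6 methyl methoxyacetate; 7 3-phenylpropanoyl chloride
Product: 8 methyl 2-methoxy-3-oxo-5-phenylpentanoate (racemic)
Conditions: 6 (2.1 equiv), LiN(i-Pr)2 (2.1 equiv), THF, −78 °C; 7 (1.0 equiv), −78 °C; cold 1 M HCl
Reagents that add atoms: none
Why: Crossed Claisen-type C-acylation of a lithium ester enolate with an acid chloride at low temperature; the second equivalent of enolate deprotonates the more acidic β-keto ester as it forms, which prevents a second acylation, and the new stereocentre is of no consequence.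

Step 5
Reactants: 8 methyl 2-methoxy-3-oxo-5-phenylpentanoate
Product: 9 methyl 2-methoxy-2-[2-(2-phenylethyl)-1,3-dioxolan-2-yl]acetate
Conditions: HOCH2CH2OH, p-TsOH·H2O (cat.), toluene, reflux, Dean–Stark
Reagents that add atoms: ethylene glycol, OCCO
Why: Acid-catalysed ketalisation with azeotropic removal of water, routine for β-keto esters: only the ketone can form a ketal, its electrophilicity is raised by the α-methoxy and ester groups, and the cyclic ketal resists loss of alcohol to an enol ether.

Step 6
Reactants: 9 methyl 2-methoxy-2-[2-(2-phenylethyl)-1,3-dioxolan-2-yl]acetate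
Product: 10 potassium 2-methoxy-2-[2-(2-phenylethyl)-1,3-dioxolan-2-yl]acetate
Conditions: KOSiMe3, THF, 20 °C; salt collected and dried in vacuo
Reagents that add atoms: potassium trimethylsilanolate, C[Si](C)(C)[O-].[K+]
Why: Anhydrous cleavage of a methyl ester with potassium trimethylsilanolate delivers the dry carboxylate salt directly, so the ketal never meets aqueous acid.

Step 7
Reactants: 10 potassium 2-methoxy-2-[2-(2-phenylethyl)-1,3-dioxolan-2-yl]acetate
Product: 11 2-methoxy-2-[2-(2-phenylethyl)-1,3-dioxolan-2-yl]acetyl chloride (ethylene ketal of 2-methoxy-3-oxo-5-phenylpentanoyl chloride)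
Conditions: (COCl)2 (excess), CH2Cl2, 0 → 20 °C; filtered, concentrated, used crude
Reagents that add atoms: oxalyl chloride, O=C(Cl)C(=O)Cl
Why: A carboxylate salt reacts with oxalyl chloride through the mixed anhydride to the acid chloride with KCl, CO and CO2 as the only other products, so no HCl arises that could open the dioxolane.

Step 8
Reactants: 5 1-methoxy-7-methyl-1,3-bis(trimethylsilyloxy)octa-1,3,6-triene; 11 2-methoxy-2-[2-(2-phenylethyl)-1,3-dioxolan-2-yl]acetyl chloride
Product: 14 methyl 2,4-dihydroxy-5-methoxy-3-(3-methylbut-2-en-1-yl)-6-(2-phenylethyl)benzoate, via acylated silyl ketene acetal 12 (not isolated), via cyclised hydroxyethoxy diketone 13 (not isolated)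
Conditions: 5 (1.3 equiv), 11, 2,6-di-tert-butyl-4-methylpyridine (2 equiv), 4 Å MS, CH2Cl2, −78 °C; TiCl4 (2 equiv) dropwise; −78 → −20 °C; cold sat. aq. NaHCO3
Reagents that add atoms: none
Why: TiCl4 activates the acid chloride, and the terminal carbon of diene 5 (future C6, carrying the prenyl group) is acylated with loss of the silyl group on the C1 oxygen, which forms C5–C6 and leaves silyl ketene acetal 12. TiCl4 then opens the dioxolane to an oxocarbenium ion at future C3, which the ketene acetal carbon (future C2) attacks in a Mukaiyama-type aldol addition that forms C2–C3 and closes the six-membered carbocycle 13; counted through the C1=C2 enol this is a favoured 6-(enolendo)-exo-trig closure. β-Elimination of the hydroxyethoxy group from C3 and enolisation of the C1 and C5 ketones give the benzene ring, so no stereocentre remains and the mixtures at the centres of 11–13 do not matter. The closest known reaction type is the Lewis acid [3+3] cyclocondensation of 1,3-bis(silyloxy)-1,3-dienes with ketal-masked 3-oxoacyl chlorides to 2,4-dihydroxybenzoates. The step needs one orientation of the two three-carbon partners: the diene terminus is its most nucleophilic carbon, and the acyl chloride is more reactive and far less hindered than the fully substituted ketal carbon, whose ionisation is slowed by the neighbouring C–OMe, so acylation comes first and afterwards only C2 can reach the ketal carbon through a six-membered ring. The hindered pyridine takes up HCl without binding TiCl4, and together with the low temperature and the cold basic quench it keeps the trisubstituted alkene from being protonated next to the new phenols.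

Step 9
Reactants: 14 methyl 2,4-dihydroxy-5-methoxy-3-(3-methylbut-2-en-1-yl)-6-(2-phenylethyl)benzoate
Product: 16 4-methoxy-2-(3-methylbut-2-en-1-yl)-5-(2-phenylethyl)benzene-1,3-diol, via resorcylic acid 15 (not isolated)
Conditions: KOH, MeOH/H2O (degassed), reflux, Ar; cold 1 M HCl to pH 5
Reagents that add atoms: none
Why: Saponification of the hindered ester gives the 2,4-dihydroxybenzoate, whose ipso carbon, ortho and para to phenoxide oxygens, is protonated by the medium and loses CO2 (protodecarboxylation of a β-resorcylic acid), while the prenyl alkene is inert to base and exclusion of air protects the electron-rich ring.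

Step 10
Reactants: 16 4-methoxy-2-(3-methylbut-2-en-1-yl)-5-(2-phenylethyl)benzene-1,3-diol
Product: 17 1,3,4-trimethoxy-2-(3-methylbut-2-en-1-yl)-5-(2-phenylethyl)benzene
Conditions: MeI, K2CO3, DMF, 40 °C, N2
Reagents that add atoms: iodomethane, CI
Why: Williamson etherification of both phenols; the carbon between them (C6) is already substituted, so C-methylation would cost the aromaticity and O-alkylation is the productive path.

Step 11
Reactants: 17 1,3,4-trimethoxy-2-(3-methylbut-2-en-1-yl)-5-(2-phenylethyl)benzene
Product: 18 2-methyl-4-[2,3,6-trimethoxy-4-(2-phenylethyl)phenyl]butan-2-ol (CNP0309409.0)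
Conditions: Co(acac)2 (cat.), PhSiH3, O2 (1 atm), THF, 20 °C
Reagents that add atoms: dioxygen, O=O
Why: Mukaiyama hydration: a cobalt hydride formed from Co(acac)2 and PhSiH3 transfers a hydrogen atom to the CH end of the trisubstituted alkene, the tertiary radical is trapped by O2, and the peroxy species is reduced by the silane to the tertiary alcohol (Markovnikov), with the arene, the ethers and the benzylic positions left alone.

## Compound list

1 | methyl acetoacetate | CC(=O)CC(=O)OC | starting material
2 | prenyl bromide (1-bromo-3-methylbut-2-ene) | CC(C)=CCBr | starting material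
3 | methyl 7-methyl-3-oxooct-6-enoate | COC(=O)CC(=O)CCC=C(C)C | intermediate
4 | methyl 7-methyl-3-(trimethylsilyloxy)octa-2,6-dienoate (E/Z mixture at C2) | COC(=O)C=C(O[Si](C)(C)C)CCC=C(C)C | intermediate
5 | 1-methoxy-7-methyl-1,3-bis(trimethylsilyloxy)octa-1,3,6-triene | COC(O[Si](C)(C)C)=CC(O[Si](C)(C)C)=CCC=C(C)C | intermediate
6 | methyl methoxyacetate | COCC(=O)OC | starting material
7 | 3-phenylpropanoyl chloride | O=C(Cl)CCc1ccccc1 | starting material
8 | methyl 2-methoxy-3-oxo-5-phenylpentanoate (racemic) | COC(C(=O)OC)C(=O)CCc1ccccc1 | intermediate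
9 | methyl 2-methoxy-2-[2-(2-phenylethyl)-1,3-dioxolan-2-yl]acetate (racemic) | COC(C(=O)OC)C1(CCc2ccccc2)OCCO1 | intermediate
10 | potassium 2-methoxy-2-[2-(2-phenylethyl)-1,3-dioxolan-2-yl]acetate (racemic) | COC(C(=O)[O-])C1(CCc2ccccc2)OCCO1.[K+] | intermediate
11 | 2-methoxy-2-[2-(2-phenylethyl)-1,3-dioxolan-2-yl]acetyl chloride (racemic) | COC(C(=O)Cl)C1(CCc2ccccc2)OCCO1 | intermediate
12 | trimethylsilyl ketene acetal of methyl 6-methoxy-4-(3-methylbut-2-en-1-yl)-3,5-dioxo-6-[2-(2-phenylethyl)-1,3-dioxolan-2-yl]hexanoate (not isolated, isomer mixture) | COC(O[Si](C)(C)C)=CC(=O)C(CC=C(C)C)C(=O)C(OC)C1(CCc2ccccc2)OCCO1 | intermediate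
13 | methyl 2-(2-hydroxyethoxy)-3-methoxy-5-(3-methylbut-2-en-1-yl)-4,6-dioxo-2-(2-phenylethyl)cyclohexane-1-carboxylate (not isolated, isomer mixture, written as the free alcohol) | COC(=O)C1C(=O)C(CC=C(C)C)C(=O)C(OC)C1(OCCO)CCc1ccccc1 | intermediate
14 | methyl 2,4-dihydroxy-5-methoxy-3-(3-methylbut-2-en-1-yl)-6-(2-phenylethyl)benzoate | COC(=O)c1c(O)c(CC=C(C)C)c(O)c(OC)c1CCc1ccccc1 | intermediate
15 | 2,4-dihydroxy-5-methoxy-3-(3-methylbut-2-en-1-yl)-6-(2-phenylethyl)benzoic acid (not isolated) | OC(=O)c1c(O)c(CC=C(C)C)c(O)c(OC)c1CCc1ccccc1 | intermediate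
16 | 4-methoxy-2-(3-methylbut-2-en-1-yl)-5-(2-phenylethyl)benzene-1,3-diol | COc1c(O)c(CC=C(C)C)c(O)cc1CCc1ccccc1 | intermediate
17 | 1,3,4-trimethoxy-2-(3-methylbut-2-en-1-yl)-5-(2-phenylethyl)benzene | COc1cc(CCc2ccccc2)c(OC)c(OC)c1CC=C(C)C | intermediate
18 | 2-methyl-4-[2,3,6-trimethoxy-4-(2-phenylethyl)phenyl]butan-2-ol | COc1cc(CCc2ccccc2)c(OC)c(OC)c1CCC(C)(C)O | target

## Step count and risks

Total step count: 11. Longest linear sequence: 8 (steps 4–11). The diene branch (steps 1–3) joins at step 8.

**Steps most likely to fail**

**1. Step 8.**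
- What may go wrong:
  - protonation of the trisubstituted alkene by acid set free in the flask, followed by capture by the neighbouring phenol oxygen;
  - closure of the open-chain intermediate through an enol oxygen instead of through C2;
  - slow bond formation at the substituted diene terminus on the way to a fully substituted ring.
- Fallback: the alkene is kept out of the ring-forming step, and the prenyl group is put on afterwards by directed ortho-metalation. It sets out from 1 and comes back to the route at 17.
  - Compound 1 is silylated as in steps 2 and 3, through methyl 3-(trimethylsilyloxy)but-2-enoate F1, to 1-methoxy-1,3-bis(trimethylsilyloxy)buta-1,3-diene F2.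
  - F2 and 11 with TiCl4 in CH2Cl2 at −78 °C should give methyl 2,4-dihydroxy-5-methoxy-6-(2-phenylethyl)benzoate F3. The diene terminus is now unhindered and no acid-sensitive group is present.
  - KOH in aqueous methanol, as in step 9, leads through 2,4-dihydroxy-5-methoxy-6-(2-phenylethyl)benzoic acid F4 to 4-methoxy-5-(2-phenylethyl)benzene-1,3-diol F5.
  - MeI and K2CO3 give 1,2,5-trimethoxy-3-(2-phenylethyl)benzene F6.
  - n-BuLi in THF at 0 °C removes the proton at C6, the only position flanked by two methoxy groups. Alkylation of the aryllithium with 2 gives 17.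

**2. Step 4.**
- What may go wrong: self-condensation of the methoxyacetate enolate, acylation on oxygen, or deprotonation of the acid chloride to a ketene.
- Fallback: aldol addition and oxidation in place of acylation. It sets out from 6 and comes back at 8.
  - The lithium enolate of 6 (LiN(i-Pr)2, THF, −78 °C) is added to 3-phenylpropanal to give methyl 3-hydroxy-2-methoxy-5-phenylpentanoate F7 as a diastereomer mixture.
  - Dess–Martin periodinane in CH2Cl2 oxidises F7 to 8.

**3. Step 9.**
- What may go wrong: incomplete saponification of the doubly ortho-substituted ester, and air oxidation of the electron-rich dihydroxyarene in hot base.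
- Fallback: methylation first, then removal of the carboxyl group from the ether-protected acid by metal-catalysed protodecarboxylation. It sets out from 14 and comes back at 17.
  - MeI and K2CO3 in DMF at 50 °C give methyl 2,4,5-trimethoxy-3-(3-methylbut-2-en-1-yl)-6-(2-phenylethyl)benzoate F8.
  - KOSiMe3 in refluxing THF, followed by cold citric acid, gives 2,4,5-trimethoxy-3-(3-methylbut-2-en-1-yl)-6-(2-phenylethyl)benzoic acid F9.
  - Ag2CO3 (cat.) and AcOH (cat.) in DMSO at 120 °C remove CO2 from this ortho-disubstituted, electron-rich acid to give 17.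

## Further compounds

F1 | step 8 | methyl 3-(trimethylsilyloxy)but-2-enoate | COC(=O)C=C(C)O[Si](C)(C)C
F2 | step 8 | 1-methoxy-1,3-bis(trimethylsilyloxy)buta-1,3-diene | COC(O[Si](C)(C)C)=CC(=C)O[Si](C)(C)C
F3 | step 8 | methyl 2,4-dihydroxy-5-methoxy-6-(2-phenylethyl)benzoate | COC(=O)c1c(O)cc(O)c(OC)c1CCc1ccccc1
F4 | step 8 | 2,4-dihydroxy-5-methoxy-6-(2-phenylethyl)benzoic acid | OC(=O)c1c(O)cc(O)c(OC)c1CCc1ccccc1
F5 | step 8 | 4-methoxy-5-(2-phenylethyl)benzene-1,3-diol | COc1c(O)cc(O)cc1CCc1ccccc1
F6 | step 8 | 1,2,5-trimethoxy-3-(2-phenylethyl)benzene | COc1cc(OC)c(OC)c(CCc2ccccc2)c1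
F7 | step 4 | methyl 3-hydroxy-2-methoxy-5-phenylpentanoate (diastereomer mixture) | COC(C(=O)OC)C(O)CCc1ccccc1
F8 | step 9 | methyl 2,4,5-trimethoxy-3-(3-methylbut-2-en-1-yl)-6-(2-phenylethyl)benzoate | COC(=O)c1c(OC)c(CC=C(C)C)c(OC)c(OC)c1CCc1ccccc1
F9 | step 9 | 2,4,5-trimethoxy-3-(3-methylbut-2-en-1-yl)-6-(2-phenylethyl)benzoic acid | OC(=O)c1c(OC)c(CC=C(C)C)c(OC)c(OC)c1CCc1ccccc1
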